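The pyranone ring (O1, C2, C3, C4, C4a, C8a; chromene numbering) is opened at the O1–C8a ether bond. On the carbocycle, C8a is ortho to the C4 ketone, and O1 sits β to that ketone, so an aryl fluoride at C8a can be displaced by the C2 alkoxide (SNAr). (S)-β-Butyrolactone supplies O1, C2 with its stereocentre, C3 and C4: an ortho-fluoroaryllithium opens it at the acyl carbon, which creates the activating C4 ketone and the C2 alkoxide in one event, and ring closure follows in the same flask. The precursor is 2-bromo-3-fluoro-1,5-dimethoxy-4-methylbenzene. Demethylation, C6 prenylation and a catalyst-controlled dearomatising geranylation at C8 finish the synthesis.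

Key step: step 3

Remark: the target is (2S,8R) and is handled as the 5-hydroxy-4,7-dione tautomer that the SMILES shows.

Step 1
Reactants: 1 1-fluoro-3,5-dimethoxybenzene
Product: 2 2,4-dibromo-3-fluoro-1,5-dimethoxybenzene
Conditions: NBS (2.05 equiv), MeCN, 0 °C → rt
Reagents that add atoms: N-bromosuccinimide, O=C1CCC(=O)N1Br
Why: Electrophilic aromatic bromination, in which each bromine should enter para to one methoxy group and ortho to the other, that is at the two equivalent positions flanking fluorine, while the more hindered position between the two methoxy groups stays free.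

Step 2
Reactants: 2 2,4-dibromo-3-fluoro-1,5-dimethoxybenzene
Product: 4 2-bromo-3-fluoro-1,5-dimethoxy-4-methylbenzene, via bromo aryllithium 3 (not isolated)
Conditions: n-BuLi (1.0 equiv), THF, −78 °C; then MeI, −78 °C → rt
Reagents that add atoms: iodomethane, CI
Why: Bromine–lithium exchange on the symmetric dibromide should stop at the monolithio stage through the stoichiometry and the low temperature (which also keeps the ortho-fluoroaryllithium from losing LiF to an aryne), and the aryllithium is then methylated by iodomethane in an SN2 alkylation.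

Step 3
Reactants: 4 2-bromo-3-fluoro-1,5-dimethoxy-4-methylbenzene; 5 (S)-β-butyrolactone
Product: 8 (2S)-5,7-dimethoxy-2,8-dimethyl-2,3-dihydro-4H-chromen-4-one, via aryllithium 6 (not isolated), via lithium alkoxide ketone 7 (not isolated)
Conditions: n-BuLi (1.05 equiv), THF, −78 °C; add to 5 (1.1 equiv), THF, −78 °C; then DMPU, −78 → 50 °C; aq NH4Cl
Reagents that add atoms: none
Why: Bromine–lithium exchange gives aryllithium 6, which attacks the strained lactone 5 at its acyl carbon (acyl–oxygen cleavage) and so creates in one event the C4 ketone and the C2 lithium alkoxide 7; on warming, this alkoxide adds to C8a, which is ortho to the new ketone, to give a Meisenheimer anion stabilised by that ketone, and loss of LiF forms the O1–C8a bond. The closest known reactions are the opening of β-lactones by organolithium reagents to β-hydroxy ketones and the intramolecular SNAr of β-alkoxy ortho-fluoroaryl ketones to chroman-4-ones. The pyranone ring closes in the 6-exo-trig mode (addition to the arene carbon, then elimination). No stereocentre is formed: C2 comes from 5 and keeps its S configuration because its C–O bond is never broken. The step needs chemoselectivity (single addition to the lactone, SNAr before retro-aldol or β-elimination) and regioselectivity between the two ortho carbons of the ketone; the first is helped by inverse addition at −78 °C and by the two ortho substituents that shield the ketone, the second is fixed because only C8a carries fluorine while C5 carries a methoxy group, a far poorer nucleofuge.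

Step 4
Reactants: 8 (2S)-5,7-dimethoxy-2,8-dimethyl-2,3-dihydro-4H-chromen-4-one
Product: 9 (2S)-5,7-dihydroxy-2,8-dimethyl-2,3-dihydro-4H-chromen-4-one
Conditions: BBr3 (5 equiv), CH2Cl2, −78 °C → rt; then MeOH, H2O
Reagents that add atoms: none
Why: Lewis acid cleavage of aryl methyl ethers, in which boron binds each methoxy oxygen and bromide attacks the methyl group (SN2) far faster than the secondary C2 of the pyranone ether, so that the ring and the C2 stereocentre should be kept.

Step 5
Reactants: 9 (2S)-5,7-dihydroxy-2,8-dimethyl-2,3-dihydro-4H-chromen-4-one; 10 prenyl bromide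
Product: 11 (2S)-5,7-dihydroxy-2,8-dimethyl-6-(3-methylbut-2-en-1-yl)-2,3-dihydro-4H-chromen-4-one
Conditions: 10 (1.1 equiv), 1 M aq KOH (1.1 equiv), 0 °C → rt
Reagents that add atoms: none
Why: C-Alkylation of the ambident 7-phenoxide in water, where hydrogen bonding to oxygen turns the anion towards carbon attack: C6 is the only ring carbon that bears hydrogen and lies between the two phenolic oxygens, so SN2 attack on prenyl bromide there is followed by tautomerisation back to the arene, whereas attack through the methyl-bearing C8 would give a more hindered, non-aromatic product.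

Step 6
Reactants: 11 (2S)-5,7-dihydroxy-2,8-dimethyl-6-(3-methylbut-2-en-1-yl)-2,3-dihydro-4H-chromen-4-one; 12 geranyl acetate
Product: 13 (2S,8R)-8-[(2E)-3,7-dimethylocta-2,6-dien-1-yl]-5-hydroxy-2,8-dimethyl-6-(3-methylbut-2-en-1-yl)-2,3-dihydro-4H-chromene-4,7(8H)-dione
Conditions: Pd2(dba)3·CHCl3 (2.5 mol%), DACH-phenyl Trost ligand (7.5 mol%) of the enantiomeric series that gives 8R, Et3N (1.1 equiv), degassed CH2Cl2, 0 °C → rt
Reagents that add atoms: none
Why: Tsuji–Trost allylic alkylation with dearomatisation (asymmetric allylic dearomatisation of a phenol), in which the zerovalent palladium complex ionises geranyl acetate, the 7-phenoxide attacks the unsubstituted terminus of the π-allyl ligand through C8, the less hindered of its two ortho carbons (methyl at C8 against prenyl at C6, O-allylation being reversible under the catalyst), and the chiral ligand (the enantiomer to be taken being fixed in a first run) selects the face of C8 so that the new quaternary centre should be 8R, the 8S epimer being a diastereomer that chromatography removes.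

Compound list
1 | 1-fluoro-3,5-dimethoxybenzene | COc1cc(F)cc(OC)c1 | starting material
2 | 2,4-dibromo-3-fluoro-1,5-dimethoxybenzene | COc1cc(OC)c(Br)c(F)c1Br | intermediate
3 | (3-bromo-2-fluoro-4,6-dimethoxyphenyl)lithium | [Li]c1c(F)c(Br)c(OC)cc1OC | intermediate
4 | 2-bromo-3-fluoro-1,5-dimethoxy-4-methylbenzene | COc1cc(OC)c(Br)c(F)c1C | intermediate
5 | (S)-β-butyrolactone, (4S)-4-methyloxetan-2-one | C[C@H]1CC(=O)O1 | starting material
6 | (2-fluoro-4,6-dimethoxy-3-methylphenyl)lithium | [Li]c1c(F)c(C)c(OC)cc1OC | intermediate
7 | lithium (2S)-4-(2-fluoro-4,6-dimethoxy-3-methylphenyl)-4-oxobutan-2-olate | C[C@H]([O-])CC(=O)c1c(F)c(C)c(OC)cc1OC.[Li+] | intermediate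
8 | (2S)-5,7-dimethoxy-2,8-dimethyl-2,3-dihydro-4H-chromen-4-one | C[C@H]1CC(=O)c2c(OC)cc(OC)c(C)c2O1 | intermediate
9 | (2S)-5,7-dihydroxy-2,8-dimethyl-2,3-dihydro-4H-chromen-4-one | C[C@H]1CC(=O)c2c(O)cc(O)c(C)c2O1 | intermediate
10 | prenyl bromide, 1-bromo-3-methylbut-2-ene | CC(C)=CCBr | starting material
11 | (2S)-5,7-dihydroxy-2,8-dimethyl-6-(3-methylbut-2-en-1-yl)-2,3-dihydro-4H-chromen-4-one | C[C@H]1CC(=O)c2c(O)c(CC=C(C)C)c(O)c(C)c2O1 | intermediate
12 | geranyl acetate, (2E)-3,7-dimethylocta-2,6-dien-1-yl acetate | CC(C)=CCC/C(C)=C/COC(C)=O | starting material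
13 | (2S,8R)-8-[(2E)-3,7-dimethylocta-2,6-dien-1-yl]-5-hydroxy-2,8-dimethyl-6-(3-methylbut-2-en-1-yl)-2,3-dihydro-4H-chromene-4,7(8H)-dione | CC(C)=CCC/C(C)=C/C[C@@]1(C)C(=O)C(CC=C(C)C)=C(O)C2=C1O[C@@H](C)CC2=O | target

Total step count: 6. Longest linear sequence: 6 steps (1 → 13).

Steps most likely to fail

Step 6. Alkylation may go to the wrong atom (the prenyl-bearing C6 or oxygen), the face selection at C8 may be poor, and the E geometry of the geranyl unit may erode through π–σ–π isomerisation of the allyl palladium complex. The basic medium may also open the pyranone by β-elimination and scramble C2. The fallback sets out from 9 and comes back at 13; it blocks C6 before the quaternary centre is made and brings in the prenyl group last. Bromination of 9 (NBS, MeCN, 0 °C) at the only free ring carbon should give (2S)-6-bromo-5,7-dihydroxy-2,8-dimethyl-2,3-dihydro-4H-chromen-4-one F1. Enantioselective alkylative dearomatisation under chiral phase-transfer catalysis follows, with geranyl bromide (CC(C)=CCC/C(C)=C/CBr), CsOH·H2O and N-(9-anthracenylmethyl)cinchonidinium bromide or its cinchoninium counterpart (whichever gives 8R) in toluene/CH2Cl2 at −40 °C. This SN2 alkylation keeps the E geometry and can only reach C8, and should give (2S,8R)-6-bromo-8-[(2E)-3,7-dimethylocta-2,6-dien-1-yl]-5-hydroxy-2,8-dimethyl-2,3-dihydro-4H-chromene-4,7(8H)-dione F2. Reductive removal of the enolic bromine (Na2SO3, THF/H2O, 0 °C) should give (2S,8R)-8-[(2E)-3,7-dimethylocta-2,6-dien-1-yl]-5-hydroxy-2,8-dimethyl-2,3-dihydro-4H-chromene-4,7(8H)-dione F3. C-Prenylation of its cyclic β-diketone carbon C6 with 10 (1 M aq KOH, 0 °C) then gives 13.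

Step 3. The aryllithium may add a second time to the ketone set free in the flask or may enolise the lactone. The lithium aldolate may undergo retro-aldol cleavage before ring closure, and the ortho-fluoroaryllithium may lose LiF to an aryne. The fallback sets out from 4 and comes back at 8; it separates acylation from ring closure and keeps the ketone masked until work-up. Aminolysis of 5 (MeNHOMe·HCl, Me2AlCl, CH2Cl2, 0 °C → rt) should give the Weinreb amide (3S)-3-hydroxy-N-methoxy-N-methylbutanamide F4. Its magnesium alkoxide (iPrMgCl, THF, −20 °C) is treated at −78 °C with aryllithium 6, made from 4 as in step 3. The chelated tetrahedral adduct is stable until aqueous work-up, which should release (3S)-1-(2-fluoro-4,6-dimethoxy-3-methylphenyl)-3-hydroxybutan-1-one F5. K2CO3 in DMF at 60 °C then closes the ring by the same SNAr to 8.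

Step 5. The phenoxide may be alkylated on oxygen, a second prenyl group may enter, or attack through C8 may give a dearomatised by-product. The fallback sets out from 9 and comes back at 11; it puts the prenyl group on oxygen first and then moves it to carbon. O-Alkylation of the free 7-hydroxyl with 10 (K2CO3, acetone, reflux; the chelated 5-hydroxyl stays untouched) should give (2S)-5-hydroxy-2,8-dimethyl-7-[(3-methylbut-2-en-1-yl)oxy]-2,3-dihydro-4H-chromen-4-one F6. The clay-promoted 1,3-shift (montmorillonite K10, CH2Cl2, 0 °C → rt) then moves the prenyl group without allylic transposition to C6, the only free ortho carbon, and gives 11.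

Further compounds
F1 | step 6 | (2S)-6-bromo-5,7-dihydroxy-2,8-dimethyl-2,3-dihydro-4H-chromen-4-one | C[C@H]1CC(=O)c2c(O)c(Br)c(O)c(C)c2O1
F2 | step 6 | (2S,8R)-6-bromo-8-[(2E)-3,7-dimethylocta-2,6-dien-1-yl]-5-hydroxy-2,8-dimethyl-2,3-dihydro-4H-chromene-4,7(8H)-dione | CC(C)=CCC/C(C)=C/C[C@@]1(C)C(=O)C(Br)=C(O)C2=C1O[C@@H](C)CC2=O
F3 | step 6 | (2S,8R)-8-[(2E)-3,7-dimethylocta-2,6-dien-1-yl]-5-hydroxy-2,8-dimethyl-2,3-dihydro-4H-chromene-4,7(8H)-dione | CC(C)=CCC/C(C)=C/C[C@@]1(C)C(=O)C=C(O)C2=C1O[C@@H](C)CC2=O
F4 | step 3 | (3S)-3-hydroxy-N-methoxy-N-methylbutanamide | C[C@H](O)CC(=O)N(C)OC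
F5 | step 3 | (3S)-1-(2-fluoro-4,6-dimethoxy-3-methylphenyl)-3-hydroxybutan-1-one | C[C@H](O)CC(=O)c1c(F)c(C)c(OC)cc1OC
F6 | step 5 | (2S)-5-hydroxy-2,8-dimethyl-7-[(3-methylbut-2-en-1-yl)oxy]-2,3-dihydro-4H-chromen-4-one | C[C@H]1CC(=O)c2c(O)cc(OCC=C(C)C)c(C)c2O1
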